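**Plan**
- The target has no stereocentre. The retrosynthesis first removes two phenol protections (4'-O-allyl, 5-O-methyl), then cuts C4–C4a of ring C, then the O1–C2 enol ether bond, and last the C8–prenyl bond and the three propiolate carbons on ring B.
- The ring closure rests on C4a of ring A: it is ortho to O1, ortho to the C5 oxygen and para to the C7 oxygen, and it is the only free carbon next to O1 because C8 carries the prenyl group.
- Forward: 3,5-dimethoxyphenol is ortho-prenylated (ring A piece); 4-hydroxy-2-methoxybenzaldehyde is allylated and homologated to a methyl arylpropiolate (ring B with C2, C3, C4).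
- Oxa-Michael addition joins the pieces (O1–C2), saponification frees the acid, and a buffered Friedel–Crafts acylation closes ring C (C4–C4a).
- Chelation-controlled cleavage of the 5-methyl ether and deallylation with Pd(PPh3)4 finish the route. The only geometric element, the Z enol ether, comes from anti addition and disappears on ring closure.

Key step: step 7

Assumption: the oxa-Michael step is drawn as giving the Z ester (anti addition); any E ester would be carried along, because the enol ether geometry can equilibrate once the acid is activated in step 7.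

**Step 1**
Reactants: 1 3,5-dimethoxyphenol; 2 prenyl bromide (1-bromo-3-methylbut-2-ene)
Product: 4 3,5-dimethoxy-2-(3-methylbut-2-enyl)phenol, via sodium 3,5-dimethoxyphenoxide 3 (not isolated)
Conditions: NaH (1.05 equiv), toluene, 0 °C → rt; then 2 (1.0 equiv), rt
Reagents that add atoms: none
Why: Ortho C-alkylation of a phenoxide held as a tight sodium ion pair in a non-coordinating solvent (SN2 on the allylic bromide, then rearomatisation) is favoured over O-alkylation, and the two ortho positions of 1 are equivalent, so a single ortho-prenyl phenol is expected.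

**Step 2**
Reactants: 5 4-hydroxy-2-methoxybenzaldehyde
Product: 6 2-methoxy-4-(prop-2-enyloxy)benzaldehyde
Conditions: allyl bromide, K2CO3, acetone, reflux
Reagents that add atoms: allyl bromide, C=CCBr
Why: Williamson etherification of the only phenol; the allyl ether resists both the basic and the acidic steps ahead and can be removed at the end without touching the prenyl alkene.

**Step 3**
Reactants: 6 2-methoxy-4-(prop-2-enyloxy)benzaldehyde
Product: 7 1-(2,2-dibromoethenyl)-2-methoxy-4-(prop-2-enyloxy)benzene
Conditions: CBr4 (2 equiv), PPh3 (4 equiv), CH2Cl2, 0 °C; hexane, filtration through silica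
Reagents that add atoms: carbon tetrabromide, BrC(Br)(Br)Br
Why: Ramirez dibromo-olefination (first stage of the Corey–Fuchs sequence) is a Wittig-type reaction that works well on electron-rich benzaldehydes and leaves the allyl ether alone.

**Step 4**
Reactants: 7 1-(2,2-dibromoethenyl)-2-methoxy-4-(prop-2-enyloxy)benzene
Product: 9 methyl 3-[2-methoxy-4-(prop-2-enyloxy)phenyl]prop-2-ynoate, via lithium arylacetylide 8 (not isolated)
Conditions: n-BuLi (2.1 equiv), THF, −78 °C; then ClCO2Me, −78 → 0 °C
Reagents that add atoms: methyl chloroformate, COC(=O)Cl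
Why: Second stage of the Corey–Fuchs sequence: bromine–lithium exchange, loss of LiBr and deprotonation give the lithium acetylide, which is acylated by the chloroformate, and at −78 °C the exchange should outrun deprotonation of the allyl ether.

**Step 5**
Reactants: 4 3,5-dimethoxy-2-(3-methylbut-2-enyl)phenol; 9 methyl 3-[2-methoxy-4-(prop-2-enyloxy)phenyl]prop-2-ynoate
Product: 10 methyl (Z)-3-[3,5-dimethoxy-2-(3-methylbut-2-enyl)phenoxy]-3-[2-methoxy-4-(prop-2-enyloxy)phenyl]prop-2-enoate
Conditions: Cs2CO3 (0.3 equiv), DMF, 70 °C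
Reagents that add atoms: none
Why: Base-catalysed oxa-Michael addition of a phenoxide to the aryl-bearing carbon of an arylpropiolate is the classical entry to β-aryloxycinnamates, and anti addition places the aryloxy group cis to the ester (Z).

**Step 6**
Reactants: 10 methyl (Z)-3-[3,5-dimethoxy-2-(3-methylbut-2-enyl)phenoxy]-3-[2-methoxy-4-(prop-2-enyloxy)phenyl]prop-2-enoate
Product: 11 (Z)-3-[3,5-dimethoxy-2-(3-methylbut-2-enyl)phenoxy]-3-[2-methoxy-4-(prop-2-enyloxy)phenyl]prop-2-enoic acid
Conditions: LiOH·H2O, THF/MeOH/H2O, rt → 40 °C; then 1 M HCl to pH 3–4, 0 °C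
Reagents that add atoms: lithium hydroxide, [Li+].[OH-]
Why: Saponification of the methyl ester, as used for β-aryloxycinnamic esters in the classical sequence; the allyl ether, the aryl vinyl ether and the prenyl group are stable to aqueous hydroxide and to brief cold dilute acid.

**Step 7**
Reactants: 11 (Z)-3-[3,5-dimethoxy-2-(3-methylbut-2-enyl)phenoxy]-3-[2-methoxy-4-(prop-2-enyloxy)phenyl]prop-2-enoic acid
Product: 13 5,7-dimethoxy-2-[2-methoxy-4-(prop-2-enyloxy)phenyl]-8-(3-methylbut-2-enyl)chromen-4-one, via mixed trifluoroacetic anhydride 12 (not isolated)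
Conditions: (CF3CO)2O (1.5 equiv), 2,6-di-tert-butyl-4-methylpyridine (2.5 equiv), CH2Cl2, 0 °C → rt
Reagents that add atoms: none
Why: Trifluoroacetic anhydride converts 11 into mixed anhydride 12, which ionises to an acylium ion stabilised as a ketene–oxocarbenium by the β-aryloxy oxygen and by ring B; C6 of the phenoxy ring (the future C4a) attacks it and gives up a proton to the hindered pyridine, forming C4–C4a. The closest known reaction is the intramolecular Friedel–Crafts acylation of β-aryloxyacrylic and β-aryloxycinnamic acids from phenol–propiolate adducts to chromones and flavones, run here with anhydride activation as in the closure of 2-aryloxybenzoic acids to xanthones. Ring C closes in a six-membered mode that is exo with respect to the acyl C=O (6-exo-trig at the anhydride, 6-exo-dig at the acylium), with the arene C=C inside the new ring. No stereocentre is formed, and Z and E acids should converge because the ionised form has a rotatable C2–C3 single bond. Site selectivity is structural: C4a is ortho to O1, ortho to the 5-oxygen and para to the 7-oxygen, it is the only free carbon next to O1 because C8 bears the prenyl group, and the alternative five-membered closure onto ring B would have to occur at C6', which is meta to both ring B oxygens. Chemoselectivity over the prenyl alkene relies on the buffered medium and on the absence of a free hydroxyl ortho to the prenyl group, and the allyl ether is inert to the anhydride.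

**Step 8**
Reactants: 13 5,7-dimethoxy-2-[2-methoxy-4-(prop-2-enyloxy)phenyl]-8-(3-methylbut-2-enyl)chromen-4-one
Product: 14 5-hydroxy-7-methoxy-2-[2-methoxy-4-(prop-2-enyloxy)phenyl]-8-(3-methylbut-2-enyl)chromen-4-one
Conditions: MgI2·OEt2 (3 equiv), toluene/THF, 70 °C; cold 0.5 M HCl work-up
Reagents that add atoms: none
Why: Chelation-controlled ether cleavage: magnesium bridges the C4 carbonyl and the 5-methoxy oxygen so that iodide removes only that methyl group by SN2, while the 7- and 2'-methyl ethers and the allyl ether lack the chelate and the mild Lewis acid should spare the prenyl alkene.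

**Step 9**
Reactants: 14 5-hydroxy-7-methoxy-2-[2-methoxy-4-(prop-2-enyloxy)phenyl]-8-(3-methylbut-2-enyl)chromen-4-one
Product: 15 5-hydroxy-2-(4-hydroxy-2-methoxyphenyl)-7-methoxy-8-(3-methylbut-2-enyl)chromen-4-one
Conditions: Pd(PPh3)4 (5 mol%), morpholine, THF, rt
Reagents that add atoms: none
Why: Tsuji–Trost deallylation: zerovalent palladium ionises the aryl allyl ether to a π-allyl complex that morpholine captures, whereas the C-bound prenyl group has no leaving group and the methyl ethers are inert.

**Compound list**
1 | 3,5-dimethoxyphenol | COc1cc(O)cc(OC)c1 | starting material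
2 | prenyl bromide (1-bromo-3-methylbut-2-ene) | CC(C)=CCBr | starting material
3 | sodium 3,5-dimethoxyphenoxide | COc1cc([O-])cc(OC)c1.[Na+] | intermediate (not isolated)
4 | 3,5-dimethoxy-2-(3-methylbut-2-enyl)phenol | COc1cc(O)c(CC=C(C)C)c(OC)c1 | intermediate
5 | 4-hydroxy-2-methoxybenzaldehyde | COc1cc(O)ccc1C=O | starting material
6 | 2-methoxy-4-(prop-2-enyloxy)benzaldehyde | COc1cc(OCC=C)ccc1C=O | intermediate
7 | 1-(2,2-dibromoethenyl)-2-methoxy-4-(prop-2-enyloxy)benzene | COc1cc(OCC=C)ccc1C=C(Br)Br | intermediate
8 | {[2-methoxy-4-(prop-2-enyloxy)phenyl]ethynyl}lithium | COc1cc(OCC=C)ccc1C#C[Li] | intermediate (not isolated)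
9 | methyl 3-[2-methoxy-4-(prop-2-enyloxy)phenyl]prop-2-ynoate | COc1cc(OCC=C)ccc1C#CC(=O)OC | intermediate
10 | methyl (Z)-3-[3,5-dimethoxy-2-(3-methylbut-2-enyl)phenoxy]-3-[2-methoxy-4-(prop-2-enyloxy)phenyl]prop-2-enoate | COc1cc(OCC=C)ccc1/C(Oc1cc(OC)cc(OC)c1CC=C(C)C)=C/C(=O)OC | intermediate
11 | (Z)-3-[3,5-dimethoxy-2-(3-methylbut-2-enyl)phenoxy]-3-[2-methoxy-4-(prop-2-enyloxy)phenyl]prop-2-enoic acid | COc1cc(OCC=C)ccc1/C(Oc1cc(OC)cc(OC)c1CC=C(C)C)=C/C(=O)O | intermediate
12 | (Z)-3-[3,5-dimethoxy-2-(3-methylbut-2-enyl)phenoxy]-3-[2-methoxy-4-(prop-2-enyloxy)phenyl]prop-2-enoic trifluoroacetic anhydride | COc1cc(OCC=C)ccc1/C(Oc1cc(OC)cc(OC)c1CC=C(C)C)=C/C(=O)OC(=O)C(F)(F)F | intermediate (not isolated)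
13 | 5,7-dimethoxy-2-[2-methoxy-4-(prop-2-enyloxy)phenyl]-8-(3-methylbut-2-enyl)chromen-4-one | COc1cc(OCC=C)ccc1-c1cc(=O)c2c(OC)cc(OC)c(CC=C(C)C)c2o1 | intermediate
14 | 5-hydroxy-7-methoxy-2-[2-methoxy-4-(prop-2-enyloxy)phenyl]-8-(3-methylbut-2-enyl)chromen-4-one | COc1cc(OCC=C)ccc1-c1cc(=O)c2c(O)cc(OC)c(CC=C(C)C)c2o1 | intermediate
15 | 5-hydroxy-2-(4-hydroxy-2-methoxyphenyl)-7-methoxy-8-(3-methylbut-2-enyl)chromen-4-one | COc1cc(O)ccc1-c1cc(=O)c2c(O)cc(OC)c(CC=C(C)C)c2o1 | target

**Step count and risks**
Total steps: 9. Longest linear sequence: 8 steps (5 → 15 through steps 2–9); step 1 supplies the other branch.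

Step 7, the ring closure. The doubly donor-stabilised anhydride may ionise or acylate too slowly under buffered conditions, while a move to stronger acid would invite protonation of the prenyl alkene and loss of material by addition or oligomerisation. The fallback closes ring C at O1–C2 instead; it sets out from 4 (with acetylide 8 made from 7 as in step 4) and returns at 13. Phenol 4 would be formylated at its only free ortho carbon (MgCl2, Et3N, paraformaldehyde, MeCN, reflux) to give 2-hydroxy-4,6-dimethoxy-3-(3-methylbut-2-enyl)benzaldehyde F1. An excess of 8 in THF at −78 °C would add to the aldehyde to give racemic 2-{1-hydroxy-3-[2-methoxy-4-(prop-2-enyloxy)phenyl]prop-2-ynyl}-3,5-dimethoxy-6-(3-methylbut-2-enyl)phenol F2. Oxidation with MnO2 in CH2Cl2 would give 1-[2-hydroxy-4,6-dimethoxy-3-(3-methylbut-2-enyl)phenyl]-3-[2-methoxy-4-(prop-2-enyloxy)phenyl]prop-2-yn-1-one F3, and base-mediated 6-endo-dig oxa-Michael cyclisation (K2CO3, acetone, reflux) should deliver 13.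

Step 5, the oxa-Michael addition. The hindered ortho-substituted phenoxide may add only sluggishly to an alkyne that is deactivated by the electron-rich ring B, and prolonged heating could bring reversal or ester exchange. The fallback makes the same C–O bond by cross-coupling; it sets out from 9 and returns at 10. Hydroiodination of 9 (NaI, AcOH, 80 °C) would give methyl (Z)-3-iodo-3-[2-methoxy-4-(prop-2-enyloxy)phenyl]prop-2-enoate F4, and copper-catalysed Ullmann-type vinylic C–O coupling with phenol 4 (CuI, N,N-dimethylglycine, Cs2CO3, dioxane, 90 °C) should give 10 with retention of the alkene geometry.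

Step 1, the ortho-prenylation. O-alkylation, attack at the para carbon between the two methoxy groups and double alkylation can all compete and erode the amount of 4. The fallback delivers the prenyl group by a sigmatropic shift; it sets out from 1 and returns at 4. O-Alkylation of 1 with 3-chloro-3-methylbut-1-yne (CuCl2·2H2O cat., DBU, MeCN, 0 °C) would give 1,3-dimethoxy-5-[(2-methylbut-3-yn-2-yl)oxy]benzene F5. Semi-hydrogenation (H2, Pd/CaCO3 poisoned with Pb(OAc)2, quinoline, EtOAc) would give 1,3-dimethoxy-5-[(2-methylbut-3-en-2-yl)oxy]benzene F6. Aromatic Claisen rearrangement (N,N-diethylaniline, 120 °C) transfers the allyl terminus to an ortho carbon and should give 4 with the regiochemistry fixed by the [3,3] shift.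

**Further compounds**
F1 | step 7 | 2-hydroxy-4,6-dimethoxy-3-(3-methylbut-2-enyl)benzaldehyde | COc1cc(OC)c(CC=C(C)C)c(O)c1C=O
F2 | step 7 | 2-{1-hydroxy-3-[2-methoxy-4-(prop-2-enyloxy)phenyl]prop-2-ynyl}-3,5-dimethoxy-6-(3-methylbut-2-enyl)phenol (racemic) | COc1cc(OCC=C)ccc1C#CC(O)c1c(OC)cc(OC)c(CC=C(C)C)c1O
F3 | step 7 | 1-[2-hydroxy-4,6-dimethoxy-3-(3-methylbut-2-enyl)phenyl]-3-[2-methoxy-4-(prop-2-enyloxy)phenyl]prop-2-yn-1-one | COc1cc(OCC=C)ccc1C#CC(=O)c1c(OC)cc(OC)c(CC=C(C)C)c1O
F4 | step 5 | methyl (Z)-3-iodo-3-[2-methoxy-4-(prop-2-enyloxy)phenyl]prop-2-enoate | COc1cc(OCC=C)ccc1/C(I)=C/C(=O)OC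
F5 | step 1 | 1,3-dimethoxy-5-[(2-methylbut-3-yn-2-yl)oxy]benzene | COc1cc(OC)cc(OC(C)(C)C#C)c1
F6 | step 1 | 1,3-dimethoxy-5-[(2-methylbut-3-en-2-yl)oxy]benzene | COc1cc(OC)cc(OC(C)(C)C=C)c1
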